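## Retrosynthetic overview

- The target (quinone numbering: C1=O, C2–OH, C3–Me, C4=O, C5–OH, C6–alkenyl) comes from its 2,5-di-O-methyl ether 18 by hydrolysis of the two vinylogous methyl esters.
- The quinone ring of 18, the only ring, is closed in one flask by a head-to-tail [3+3] union of two (E)-3-methoxyacrylate halves. Ester 9 supplies C5(OMe)–C6(alkenyl)–C1(=O) and acid chloride 14 supplies C2(OMe)–C3(Me)–C4(=O). The C4–C5 bond forms first, then the C1–C2 bond.
- Enabling feature: the ring is two O–C–C(alkyl)–C–O units. In each, the enol-ether carbon (C5, C2) carries a vinylic H cis to its own carbonyl (C1, C4), so it can be lithiated and made a donor. Both new bonds then join two oxygen-bearing carbons of like polarity.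
- 9 comes from methyl (Z)-heptadec-12-enoate 6 by formylation and O-methylation; 6 comes from a Z-selective Wittig reaction of pentanal with the ylide of methyl 12-bromododecanoate. 14 comes from methyl propionate and methyl formate.

Key step: step 8

Remark on the chemistry: the 2,5-dihydroxy-1,4-benzoquinone core has two degenerate tautomers (proton shift between the oxygens on C1/C2 and on C4/C5). A precursor with C=O at C1/C4 and OMe at C2/C5 therefore gives the compound as drawn.

## Route

Step 1
Reactants: 1 12-bromododecanoic acid
Product: 2 methyl 12-bromododecanoate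
Conditions: MeOH, cat. H2SO4, reflux
Reagents that add atoms: methanol, CO
Why: Fischer esterification driven by excess methanol; the primary bromide is inert under these conditions.

Step 2
Reactants: 2 methyl 12-bromododecanoate
Product: 3 (12-methoxy-12-oxododecyl)triphenylphosphonium bromide
Conditions: PPh3, MeCN, reflux
Reagents that add atoms: triphenylphosphine, c1ccc(cc1)P(c1ccccc1)c1ccccc1
Why: SN2 quaternisation of triphenylphosphine by the unhindered primary bromide should give the phosphonium salt cleanly.

Step 3
Reactants: 3 (12-methoxy-12-oxododecyl)triphenylphosphonium bromide; 4 pentanal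
Product: 6 methyl (Z)-heptadec-12-enoate, via phosphorus ylide 5 (not isolated)
Conditions: NaN(SiMe3)2 (1.0 equiv), THF, −78 → 0 °C; then 4, −78 °C → rt
Reagents that add atoms: none
Why: Wittig olefination of a non-stabilised, lithium-free ylide with an aliphatic aldehyde, where the kinetically formed cis-oxaphosphetane should give the (Z)-alkene; the phosphonium α-CH is more acidic than the ester α-CH.

Step 4
Reactants: 6 methyl (Z)-heptadec-12-enoate; 7 methyl formate
Product: 9 methyl (E)-3-methoxy-2-[(Z)-pentadec-10-en-1-yl]acrylate, via sodium enolate 8 (not isolated)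
Conditions: NaH, 7 (excess), cat. MeOH, THF, 0 °C → rt; then Me2SO4, DMF, rt; chromatography
Reagents that add atoms: dimethyl sulfate, COS(=O)(=O)OC
Why: crossed Claisen condensation (formylation) driven by formation of the stabilised enolate, then O-methylation with a hard electrophile in a dipolar aprotic solvent, which should favour the (E)-enol ether (OMe trans to the ester) as in standard β-methoxyacrylate preparations.

Step 5
Reactants: 10 methyl propionate; 7 methyl formate
Product: 12 methyl (E)-3-methoxy-2-methylacrylate, via sodium enolate 11 (not isolated)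
Conditions: NaH, 7 (excess), cat. MeOH, Et2O, 0 °C → rt; then Me2SO4, DMF, rt; distillation
Reagents that add atoms: dimethyl sulfate, COS(=O)(=O)OC
Why: the same Claisen formylation and O-methylation sequence, a standard entry to this (E)-β-methoxyacrylate.

Step 6
Reactants: 12 methyl (E)-3-methoxy-2-methylacrylate
Product: 13 sodium (E)-3-methoxy-2-methylacrylate
Conditions: NaOH (1.0 equiv), H2O/MeOH, rt → 50 °C; evaporate and dry
Reagents that add atoms: sodium hydroxide, [Na+].[OH-]
Why: saponification of the methyl ester; the enol ether is stable to base, and isolation as the dry sodium salt avoids acid contact.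

Step 7
Reactants: 13 sodium (E)-3-methoxy-2-methylacrylate
Product: 14 (E)-3-methoxy-2-methylacryloyl chloride
Conditions: (COCl)2 (1.1 equiv), Et2O, 0 °C → rt; filter, distil
Reagents that add atoms: oxalyl chloride, ClC(=O)C(=O)Cl
Why: acyl chloride formation from the carboxylate salt, which liberates no HCl and so should spare the acid-sensitive enol ether and its (E) geometry.

Step 8
Reactants: 9 methyl (E)-3-methoxy-2-[(Z)-pentadec-10-en-1-yl]acrylate; 14 (E)-3-methoxy-2-methylacryloyl chloride
Product: 18 2,5-dimethoxy-3-methyl-6-[(Z)-pentadec-10-en-1-yl]cyclohexa-2,5-diene-1,4-dione, via vinyllithium 15 (not isolated), via divinyl ketone 16 (not isolated), via lithiated divinyl ketone 17 (not isolated)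
Conditions: lithium 2,2,6,6-tetramethylpiperidide (1.05 equiv), THF, −95 °C; then 14 (1.05 equiv), −95 → −78 °C; then lithium 2,2,6,6-tetramethylpiperidide (1.1 equiv), −78 → −40 °C; 1 M HCl
Reagents that add atoms: none
Why: Proposed new method: the amide base removes the vinylic C3–H of 9 (future quinone C5), which sits on the methoxy-bearing carbon cis to the ester carbonyl, to give the chelated vinyllithium 15 (polarity reversal of an otherwise electrophilic carbon), and 15 is acylated by 14 to form the C4–C5 bond in divinyl ketone 16; the second equivalent of base then removes the only vinylic hydrogen of 16 (cis to the new ketone) and vinyllithium 17 attacks the methyl ester with loss of methoxide to form the C1–C2 bond, so the quinone appears directly at its final oxidation level. The closest known reaction types are the β-lithiation of (E)-3-alkoxyacrylates with trapping by carbonyl electrophiles and the Parham-type cyclisation of a vinyllithium onto an internal ester; a head-to-tail double acylation of two such acrylates to a quinone is not established. The quinone ring closes by a 6-exo-trig acylation within a planar U-shaped divinyl ketone, which requires each acyl carbon to sit cis to the reacting enol-ether carbon, and this is fixed by the (E) geometry of 9 and 14 and kept by the configurationally stable chelated vinyllithiums. No stereocenter is formed and the remote (Z)-alkene is inert to the hindered amide base. The step needs cross-coupling over homo-coupling and a head-to-tail orientation: only 9 is metalated before 14 is added, the acyl chloride of 14 is far more electrophilic than the methyl ester of 15 or the doubly donor-substituted ketone of 16, and each half has exactly one donor and one acceptor terminus.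

Step 9
Reactants: 18 2,5-dimethoxy-3-methyl-6-[(Z)-pentadec-10-en-1-yl]cyclohexa-2,5-diene-1,4-dione
Product: 19 2,5-dihydroxy-3-methyl-6-[(Z)-pentadec-10-en-1-yl]cyclohexa-2,5-diene-1,4-dione
Conditions: 2 M NaOH, MeOH/THF, argon, 50 °C; then 2 M HCl to pH 1
Reagents that add atoms: sodium hydroxide, [Na+].[OH-]
Why: hydrolysis of the two vinylogous methyl esters by addition–elimination of hydroxide at C2 and C5, the standard conversion of 2,5-dimethoxyquinones into 2,5-dihydroxyquinones; the isolated (Z)-alkene is not affected.

## Compound list

1 | 12-bromododecanoic acid | OC(=O)CCCCCCCCCCCBr | starting material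
2 | methyl 12-bromododecanoate | COC(=O)CCCCCCCCCCCBr | intermediate
3 | (12-methoxy-12-oxododecyl)triphenylphosphonium bromide | COC(=O)CCCCCCCCCCC[P+](c1ccccc1)(c1ccccc1)c1ccccc1.[Br-] | intermediate
4 | pentanal | CCCCC=O | starting material
5 | methyl 12-(triphenylphosphoranylidene)dodecanoate (ylide) | COC(=O)CCCCCCCCCCC=P(c1ccccc1)(c1ccccc1)c1ccccc1 | intermediate (not isolated)
6 | methyl (Z)-heptadec-12-enoate | CCCC/C=C\CCCCCCCCCCC(=O)OC | intermediate
7 | methyl formate | COC=O | starting material
8 | sodium enolate of methyl (Z)-2-formylheptadec-12-enoate (enolate geometry not defined) | [Na+].[O-]C=C(CCCCCCCCC/C=C\CCCC)C(=O)OC | intermediate (not isolated)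
9 | methyl (E)-3-methoxy-2-[(Z)-pentadec-10-en-1-yl]acrylate | CO/C=C(\CCCCCCCCC/C=C\CCCC)C(=O)OC | intermediate
10 | methyl propionate | CCC(=O)OC | starting material
11 | sodium enolate of methyl 2-formylpropanoate (enolate geometry not defined) | [Na+].[O-]C=C(C)C(=O)OC | intermediate (not isolated)
12 | methyl (E)-3-methoxy-2-methylacrylate | CO/C=C(\C)C(=O)OC | intermediate
13 | sodium (E)-3-methoxy-2-methylacrylate | CO/C=C(\C)C(=O)[O-].[Na+] | intermediate
14 | (E)-3-methoxy-2-methylacryloyl chloride | CO/C=C(\C)C(Cl)=O | intermediate
15 | methyl (E)-3-lithio-3-methoxy-2-[(Z)-pentadec-10-en-1-yl]acrylate | CO/C([Li])=C(\CCCCCCCCC/C=C\CCCC)C(=O)OC | intermediate (not isolated)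
16 | methyl (2E,5E)-3,6-dimethoxy-5-methyl-4-oxo-2-[(Z)-pentadec-10-en-1-yl]hexa-2,5-dienoate | COC(=O)/C(CCCCCCCCC/C=C\CCCC)=C(/OC)C(=O)/C(C)=C/OC | intermediate (not isolated)
17 | methyl (2E,5E)-6-lithio-3,6-dimethoxy-5-methyl-4-oxo-2-[(Z)-pentadec-10-en-1-yl]hexa-2,5-dienoate | COC(=O)/C(CCCCCCCCC/C=C\CCCC)=C(/OC)C(=O)/C(C)=C(/OC)[Li] | intermediate (not isolated)
18 | 2,5-dimethoxy-3-methyl-6-[(Z)-pentadec-10-en-1-yl]cyclohexa-2,5-diene-1,4-dione | CCCC/C=C\CCCCCCCCCC1=C(OC)C(=O)C(C)=C(OC)C1=O | intermediate
19 | 2,5-dihydroxy-3-methyl-6-[(Z)-pentadec-10-en-1-yl]cyclohexa-2,5-diene-1,4-dione | CCCC/C=C\CCCCCCCCCC1=C(O)C(=O)C(C)=C(O)C1=O | target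

## Step count and risks

Total step count: 9. Longest linear sequence: 6 steps (steps 1, 2, 3, 4, 8, 9).

Steps most likely to fail:

1. Step 8 (proposed new method). Three processes may spoil it:
   - kinetic deprotonation of 16 at the allylic CH2 on the ester-bearing carbon (vinylogous enolisation) in place of vinylic lithiation;
   - self-condensation of 15 if the temperature rises before 14 is added;
   - attack of excess base on the quinone once it has formed.

   Fallback (known chemistry), setting out from pentanal 4 and coming back at 18. Commercial 10-bromodecan-1-ol and PPh3 (MeCN, reflux) should give (10-hydroxydecyl)triphenylphosphonium bromide F1. Its ylide (NaN(SiMe3)2, 2 equiv, THF, −78 °C) with 4 should give (Z)-pentadec-10-en-1-ol F2, and CBr4/PPh3 (CH2Cl2, 0 °C) should convert this into (Z)-15-bromopentadec-5-ene F3. Separately, commercial 1,2,4,5-tetramethoxybenzene is lithiated (n-BuLi, THF, 0 °C) and methylated (MeI) to 1,2,4,5-tetramethoxy-3-methylbenzene F4. A second lithiation of F4 (n-BuLi, TMEDA, THF) and alkylation with F3 should give 1,2,4,5-tetramethoxy-3-methyl-6-[(Z)-pentadec-10-en-1-yl]benzene F5. Oxidative demethylation with (NH4)2Ce(NO3)6 in MeCN/H2O at 0 °C should then deliver 18.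

2. Step 4. Self-Claisen condensation of the long-chain ester may compete with formylation, and O-methylation may give an E/Z mixture in which only the (E)-isomer can be lithiated in step 8.

   Fallback, setting out from 6 and coming back at 9. Enolisation of 6 (LiN(iPr)2, THF, −78 °C) and silylation (Me3SiCl) should give the ketene silyl acetal [(12Z)-1-methoxyheptadeca-1,12-dien-1-yl]oxytrimethylsilane F6. A Mukaiyama-type reaction with HC(OMe)3 (cat. Me3SiOTf, CH2Cl2, −78 °C) should give methyl (Z)-2-(dimethoxymethyl)heptadec-12-enoate F7. Acid-catalysed loss of methanol (cat. TsOH, toluene, reflux with removal of MeOH) should give 9 under thermodynamic control of the enol-ether geometry.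

3. Step 9. Hydrolysis of the second vinylogous ester may stall after the first has produced an electron-rich anion, and the hydroxyquinone may degrade oxidatively in hot alkali.

   Fallback, setting out from 18 and coming back at 19. Reduction with Na2S2O4 (EtOAc/H2O, rt) should give 2,5-dimethoxy-3-methyl-6-[(Z)-pentadec-10-en-1-yl]benzene-1,4-diol F8. Ether cleavage with BBr3 (CH2Cl2, −78 → 0 °C, aqueous work-up) should give 3-methyl-6-[(Z)-pentadec-10-en-1-yl]benzene-1,2,4,5-tetrol F9. Air oxidation (O2, EtOAc/aqueous NaHCO3, rt, then acidification) should give 19.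

Further compounds
F1 | step 8 | (10-hydroxydecyl)triphenylphosphonium bromide | OCCCCCCCCCC[P+](c1ccccc1)(c1ccccc1)c1ccccc1.[Br-]
F2 | step 8 | (Z)-pentadec-10-en-1-ol | CCCC/C=C\CCCCCCCCCO
F3 | step 8 | (Z)-15-bromopentadec-5-ene | CCCC/C=C\CCCCCCCCCBr
F4 | step 8 | 1,2,4,5-tetramethoxy-3-methylbenzene | COc1cc(OC)c(OC)c(C)c1OC
F5 | step 8 | 1,2,4,5-tetramethoxy-3-methyl-6-[(Z)-pentadec-10-en-1-yl]benzene | CCCC/C=C\CCCCCCCCCc1c(OC)c(OC)c(C)c(OC)c1OC
F6 | step 4 | [(12Z)-1-methoxyheptadeca-1,12-dien-1-yl]oxytrimethylsilane (mixture at C1=C2) | CCCC/C=C\CCCCCCCCCC=C(OC)O[Si](C)(C)C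
F7 | step 4 | methyl (Z)-2-(dimethoxymethyl)heptadec-12-enoate (racemic) | CCCC/C=C\CCCCCCCCCC(C(OC)OC)C(=O)OC
F8 | step 9 | 2,5-dimethoxy-3-methyl-6-[(Z)-pentadec-10-en-1-yl]benzene-1,4-diol | CCCC/C=C\CCCCCCCCCc1c(O)c(OC)c(C)c(O)c1OC
F9 | step 9 | 3-methyl-6-[(Z)-pentadec-10-en-1-yl]benzene-1,2,4,5-tetrol | CCCC/C=C\CCCCCCCCCc1c(O)c(O)c(C)c(O)c1O
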